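**Retrosynthetic overview**

- The (3R)-isoflavanone is traced back to a (3R,4S)-3-aryl-4-acetoxychroman carrying a 7-O-silyl group; acetate methanolysis, oxidation of C4–OH to the ketone and fluoride desilylation are the last three operations.
- Key disconnection: C3–C1' (ring B aryl) and C4–O are both made across the C3=C4 bond of an 8-prenyl-7-silyloxy-2H-chromene by enantioselective palladium oxyarylation with (2,2-dimethylchroman-6-yl)boronic acid and acetate.
- Feature used: in the 2H-chromene, C4 is benzylic to ring A (para to the 7-oxygen), so palladium settles there and the aryl goes to C3. The single C3–H then lies anti to palladium and C4a has no hydrogen, so β-hydride loss is closed and oxygen is captured at C4.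
- The chromene comes from 7-hydroxychroman-4-one (1,1-dimethylpropargyl ether, semihydrogenation, aromatic Claisen shift to C8, silylation, reduction, dehydration); the boronic acid comes from 6-bromo-2,2-dimethylchroman.
- Ring order: no ring is built. Rings A and C (the benzopyranone) and the chroman of ring B are bought intact; the route adds two skeletal bonds and the C3 stereocentre.

Key step: step 8

Remarks on the chemistry (assumptions):
- 3-Chloro-3-methylbut-1-yne and 6-bromo-2,2-dimethylchroman are taken as catalogue chemicals; "prenyl" means 3-methylbut-2-en-1-yl.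
- The 7-OH is carried as a triisopropylsilyl ether, because buffered fluoride at the end spares both the enolisable C3–H of the α-aryl ketone and the acid-sensitive ortho-prenyl phenol.
- C4 of the key product is drawn trans to the aryl group (anti acetate attack); a cis C4 epimer would converge at the ketone in step 10.
- The sense of induction of the pyridine-oxazoline ligand on this substrate is not known in advance; the (S)-ligand is written, and its mirror image is used if the first run gives the (3S) series.

**Route**

Step 1
Reactants: 1 7-hydroxychroman-4-one; 2 3-chloro-3-methylbut-1-yne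
Product: 3 7-[(2-methylbut-3-yn-2-yl)oxy]chroman-4-one
Conditions: K2CO3, KI, CuI (cat.), acetone, 60 °C
Reagents that add atoms: 3-chloro-3-methylbut-1-yne (compound 2), CC(C)(Cl)C#C
Why: Copper-assisted Williamson-type etherification, in which the phenoxide of 1 (its only acidic site) substitutes the tertiary propargylic chloride through a copper acetylide, the standard entry to 1,1-dimethylpropargyl aryl ethers; the chromanone tolerates K2CO3.

Step 2
Reactants: 3 7-[(2-methylbut-3-yn-2-yl)oxy]chroman-4-one
Product: 4 7-[(2-methylbut-3-en-2-yl)oxy]chroman-4-one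
Conditions: H2 (1 atm), Pd/CaCO3 poisoned by Pb(OAc)2 (Lindlar catalyst), quinoline, EtOAc, rt
Reagents that add atoms: none
Why: Lindlar semihydrogenation should stop the terminal alkyne at the vinyl stage on the quinoline-poisoned catalyst, leaving the aryl ketone and the ether untouched.

Step 3
Reactants: 4 7-[(2-methylbut-3-en-2-yl)oxy]chroman-4-one
Product: 6 7-hydroxy-8-(3-methylbut-2-en-1-yl)chroman-4-one, via ortho-dienone 5 (not isolated)
Conditions: PhNEt2, 130 °C
Reagents that add atoms: none
Why: Aromatic Claisen rearrangement ([3,3]-sigmatropic shift) of the 1,1-dimethylallyl ether should deliver the inverted (prenyl) chain to C8, the ortho carbon flanked by both ring A oxygens and the usual site in 7-allyloxy benzopyranones, after which dienone 5 tautomerises to the phenol.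

Step 4
Reactants: 6 7-hydroxy-8-(3-methylbut-2-en-1-yl)chroman-4-one
Product: 7 8-(3-methylbut-2-en-1-yl)-7-[(triisopropylsilyl)oxy]chroman-4-one
Conditions: TIPSCl, imidazole, DMF, rt
Reagents that add atoms: triisopropylsilyl chloride (TIPSCl), CC(C)[Si](Cl)(C(C)C)C(C)C
Why: Imidazole-mediated O-silylation of the acidic phenol; the bulky silyl ether should withstand hydride, mild base, AcOH and the palladium step.

Step 5
Reactants: 7 8-(3-methylbut-2-en-1-yl)-7-[(triisopropylsilyl)oxy]chroman-4-one
Product: 8 rac-8-(3-methylbut-2-en-1-yl)-7-[(triisopropylsilyl)oxy]chroman-4-ol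
Conditions: NaBH4, THF/EtOH, 0 °C
Reagents that add atoms: none
Why: Borohydride reduction of the aryl ketone; the new C4 centre is formed racemic without consequence because it is removed in step 6, and the alkene and hindered silyl ether should survive the short, cold reaction.

Step 6
Reactants: 8 rac-8-(3-methylbut-2-en-1-yl)-7-[(triisopropylsilyl)oxy]chroman-4-ol
Product: 10 8-(3-methylbut-2-en-1-yl)-7-[(triisopropylsilyl)oxy]-2H-chromene, via C4 mesylate 9 (not isolated)
Conditions: MsCl, Et3N, CH2Cl2, 0 °C → rt; then DBU, rt → 40 °C
Reagents that add atoms: none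
Why: Dehydration by mesylation and base-mediated elimination; the benzylic mesylate, activated by the para 7-oxygen and ortho O1, should lose sulfonate readily to give the conjugated C3=C4 alkene without protic acid that could touch the prenyl group.

Step 7
Reactants: 11 6-bromo-2,2-dimethylchroman
Product: 14 (2,2-dimethylchroman-6-yl)boronic acid, via aryllithium 12 (not isolated), via lithium triisopropoxyborate 13 (not isolated)
Conditions: n-BuLi, THF, −78 °C; B(OiPr)3, −78 °C → rt; 1 M HCl
Reagents that add atoms: triisopropyl borate, CC(C)OB(OC(C)C)OC(C)C; water, O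
Why: Bromine–lithium exchange, borylation of the aryllithium to the ate complex and acidic hydrolysis, a standard boronic acid preparation that the dialkyl aryl ether tolerates.

Step 8
Reactants: 10 8-(3-methylbut-2-en-1-yl)-7-[(triisopropylsilyl)oxy]-2H-chromene; 14 (2,2-dimethylchroman-6-yl)boronic acid
Product: 16 (3R,4S)-3-(2,2-dimethylchroman-6-yl)-8-(3-methylbut-2-en-1-yl)-7-[(triisopropylsilyl)oxy]chroman-4-yl acetate, via syn benzylpalladium adduct 15 (not isolated)
Conditions: Pd(OAc)2 (10 mol%), (S)-4-tert-butyl-2-[5-(trifluoromethyl)pyridin-2-yl]-4,5-dihydrooxazole (12 mol%), p-benzoquinone (2 equiv), LiOAc (2 equiv), AcOH (10 equiv), ClCH2CH2Cl, 30 °C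
Reagents that add atoms: (2,2-dimethylchroman-6-yl)boronic acid (compound 14), OB(O)c1ccc2OC(C)(C)CCc2c1; acetic acid, CC(=O)O
Why: Proposed new method: boronic acid 14 transmetalates to the ligand-bound divalent palladium acetate and the aryl–palladium species adds syn across C3=C4 of 10, aryl to C3 and palladium to the ring A benzylic carbon C4 (adduct 15, held as an η3-benzyl complex); acetate then opens this complex at C4 on the face opposite palladium, and benzoquinone with AcOH returns zerovalent palladium to the divalent state. The closest known reaction types are the palladium-mediated oxyarylation of 2H-chromenes with ortho-metalated phenols (aryl to C3, oxygen to C4), the enantioselective oxidative Heck arylation of cyclic alkenes with arylboronic acids under pyridine-oxazoline ligands, and the benzoquinone-assisted acetate attack on π-allyl palladium in diene diacetoxylation; what is new is the intermolecular, enantioselective pairing of a boronic acid with acetate on a chromene. No ring is closed. C3 is set in the migratory insertion, where the tert-butyl group of the oxazoline should decide which face of the flat, C2-unsubstituted chromene binds; C4 follows from C3 through syn insertion and anti acetate attack (trans), and because C4 becomes the ketone only C3 has to be right. The step needs regioselectivity (aryl to C3), which benzylic and 7-oxygen stabilisation of palladium at C4 should secure, and it needs oxygen capture to outrun β-hydride elimination, which is blocked because the one hydrogen on C3 lies anti to palladium and C4a bears none. The trisubstituted, unactivated prenyl alkene should insert far more slowly than the cis-styrenyl C3=C4 bond, and the silyl and chroman ethers are inert.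

Step 9
Reactants: 16 (3R,4S)-3-(2,2-dimethylchroman-6-yl)-8-(3-methylbut-2-en-1-yl)-7-[(triisopropylsilyl)oxy]chroman-4-yl acetate
Product: 17 (3R,4S)-3-(2,2-dimethylchroman-6-yl)-8-(3-methylbut-2-en-1-yl)-7-[(triisopropylsilyl)oxy]chroman-4-ol
Conditions: K2CO3, MeOH/THF, rt
Reagents that add atoms: none
Why: Base-catalysed transesterification (acyl–oxygen cleavage) frees the C4 alcohol without touching C3, which carries no acidifying group at this stage; the hindered aryl silyl ether on an electron-rich ring should resist carbonate in methanol.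

Step 10
Reactants: 17 (3R,4S)-3-(2,2-dimethylchroman-6-yl)-8-(3-methylbut-2-en-1-yl)-7-[(triisopropylsilyl)oxy]chroman-4-ol
Product: 18 (3R)-3-(2,2-dimethylchroman-6-yl)-8-(3-methylbut-2-en-1-yl)-7-[(triisopropylsilyl)oxy]chroman-4-one
Conditions: Dess–Martin periodinane, NaHCO3, CH2Cl2, 0 °C → rt
Reagents that add atoms: none
Why: Dess–Martin oxidation converts the benzylic alcohol to the ketone under near-neutral, bicarbonate-buffered conditions that should not enolise the new α-aryl ketone, so the C3 configuration is carried over unchanged; the prenyl alkene and silyl ether are inert.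

Step 11
Reactants: 18 (3R)-3-(2,2-dimethylchroman-6-yl)-8-(3-methylbut-2-en-1-yl)-7-[(triisopropylsilyl)oxy]chroman-4-one
Product: 19 (3R)-3-(2,2-dimethylchroman-6-yl)-7-hydroxy-8-(3-methylbut-2-en-1-yl)chroman-4-one
Conditions: TBAF, AcOH (1.2 equiv each), THF, 0 °C
Reagents that add atoms: none
Why: Fluoride desilylation of the aryl silyl ether, fast here because the phenoxide is para to the ketone; the acetic acid buffer should keep the medium too weakly basic to enolise C3 and no protic acid strong enough to cyclise the ortho-prenyl phenol is present.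

**Compound list**

1 | 7-hydroxychroman-4-one | O=C1CCOc2cc(O)ccc12 | starting material
2 | 3-chloro-3-methylbut-1-yne | CC(C)(Cl)C#C | starting material
3 | 7-[(2-methylbut-3-yn-2-yl)oxy]chroman-4-one | C#CC(C)(C)Oc1ccc2C(=O)CCOc2c1 | intermediate
4 | 7-[(2-methylbut-3-en-2-yl)oxy]chroman-4-one | C=CC(C)(C)Oc1ccc2C(=O)CCOc2c1 | intermediate
5 | 8-(3-methylbut-2-en-1-yl)-2,3-dihydro-8H-chromene-4,7-dione (ortho-dienone, racemic at C8) | CC(C)=CCC1C(=O)C=CC2=C1OCCC2=O | intermediate (not isolated)
6 | 7-hydroxy-8-(3-methylbut-2-en-1-yl)chroman-4-one | CC(C)=CCc1c(O)ccc2C(=O)CCOc12 | intermediate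
7 | 8-(3-methylbut-2-en-1-yl)-7-[(triisopropylsilyl)oxy]chroman-4-one | CC(C)=CCc1c(O[Si](C(C)C)(C(C)C)C(C)C)ccc2C(=O)CCOc12 | intermediate
8 | rac-8-(3-methylbut-2-en-1-yl)-7-[(triisopropylsilyl)oxy]chroman-4-ol | CC(C)=CCc1c(O[Si](C(C)C)(C(C)C)C(C)C)ccc2C(O)CCOc12 | intermediate
9 | rac-8-(3-methylbut-2-en-1-yl)-7-[(triisopropylsilyl)oxy]chroman-4-yl methanesulfonate | CC(C)=CCc1c(O[Si](C(C)C)(C(C)C)C(C)C)ccc2C(OS(C)(=O)=O)CCOc12 | intermediate (not isolated)
10 | 8-(3-methylbut-2-en-1-yl)-7-[(triisopropylsilyl)oxy]-2H-chromene | CC(C)=CCc1c(O[Si](C(C)C)(C(C)C)C(C)C)ccc2C=CCOc12 | intermediate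
11 | 6-bromo-2,2-dimethylchroman | CC1(C)CCc2cc(Br)ccc2O1 | starting material
12 | (2,2-dimethylchroman-6-yl)lithium | [Li]c1ccc2OC(C)(C)CCc2c1 | intermediate (not isolated)
13 | lithium (2,2-dimethylchroman-6-yl)tri(propan-2-yloxy)borate | [Li+].CC(C)O[B-](OC(C)C)(OC(C)C)c1ccc2OC(C)(C)CCc2c1 | intermediate (not isolated)
14 | (2,2-dimethylchroman-6-yl)boronic acid | OB(O)c1ccc2OC(C)(C)CCc2c1 | intermediate
15 | (3R,4R)-C4 benzylpalladium acetate adduct, aryl and palladium cis, chiral ligand omitted | CC(C)=CCc1c(O[Si](C(C)C)(C(C)C)C(C)C)ccc2c1OC[C@@H](c1ccc3OC(C)(C)CCc3c1)[C@H]2[Pd]OC(C)=O | intermediate (not isolated)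
16 | (3R,4S)-3-(2,2-dimethylchroman-6-yl)-8-(3-methylbut-2-en-1-yl)-7-[(triisopropylsilyl)oxy]chroman-4-yl acetate | CC(C)=CCc1c(O[Si](C(C)C)(C(C)C)C(C)C)ccc2c1OC[C@@H](c1ccc3OC(C)(C)CCc3c1)[C@@H]2OC(C)=O | intermediate
17 | (3R,4S)-3-(2,2-dimethylchroman-6-yl)-8-(3-methylbut-2-en-1-yl)-7-[(triisopropylsilyl)oxy]chroman-4-ol | CC(C)=CCc1c(O[Si](C(C)C)(C(C)C)C(C)C)ccc2c1OC[C@@H](c1ccc3OC(C)(C)CCc3c1)[C@@H]2O | intermediate
18 | (3R)-3-(2,2-dimethylchroman-6-yl)-8-(3-methylbut-2-en-1-yl)-7-[(triisopropylsilyl)oxy]chroman-4-one | CC(C)=CCc1c(O[Si](C(C)C)(C(C)C)C(C)C)ccc2c1OC[C@@H](c1ccc3OC(C)(C)CCc3c1)C2=O | intermediate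
19 | (3R)-3-(2,2-dimethylchroman-6-yl)-7-hydroxy-8-(3-methylbut-2-en-1-yl)chroman-4-one | CC(C)=CCc1c(O)ccc2c1OC[C@@H](c1ccc3OC(C)(C)CCc3c1)C2=O | target

**Step count and risks**

Total step count: 11. Longest linear sequence: 10 (steps 1–6, then 8–11); step 7 is the side branch.

Steps most likely to fail:

1. Step 8 (proposed new method). What may go wrong: protonolysis of the C4–palladium bond before acetate attack (net hydroarylation), protodeboronation or homocoupling of the boronic acid outrunning insertion, weak facial discrimination by the ligand, or acid-promoted ionisation of the benzylic acetate with loss of the C3 hydrogen. Fallback by known chemistry, setting out from ketone 7 and bromide 11 and coming back to the route at ketone 18: palladium-catalysed ketone α-arylation of 7 with 11 (Pd2(dba)3, XPhos, K3PO4, toluene, 90 °C) should give racemic 3-(2,2-dimethylchroman-6-yl)-8-(3-methylbut-2-en-1-yl)-7-[(triisopropylsilyl)oxy]chroman-4-one F1. Noyori asymmetric transfer hydrogenation under dynamic kinetic resolution (RuCl[(R,R)-TsDPEN](p-cymene), HCO2H/Et3N, EtOAc, 40 °C), in which the amine keeps the C3 epimers in equilibrium while one is reduced, should then give the cis alcohol (3R,4R)-3-(2,2-dimethylchroman-6-yl)-8-(3-methylbut-2-en-1-yl)-7-[(triisopropylsilyl)oxy]chroman-4-ol F2; the (R,R) catalyst is expected to give the 4R carbinol by analogy with simple aryl ketones. Dess–Martin oxidation as in step 10 returns 18.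

2. Step 3. What may go wrong: migration of the allyl unit to C6 instead of C8, or onward reaction of the ortho-prenyl phenol at the reaction temperature (closure onto the phenol oxygen, abnormal Claisen shift). Fallback, setting out from 1 and coming back at 6: iodination between the two ring A oxygens (I2, KI, aqueous NH3, 0 °C), with the regiochemistry checked on the iodide before more material is committed, should give 7-hydroxy-8-iodochroman-4-one F3. Stille coupling with tributyl(3-methylbut-2-en-1-yl)stannane (Pd(PPh3)4, DMF, 90 °C), which transfers the prenyl group through its CH2 terminus, then gives 6.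

3. Step 11. What may go wrong: enolisation at C3 of the α-aryl ketone under fluoride or the liberated phenoxide, eroding the enantiomeric purity set in step 8. Fallback, setting out from alcohol 17 and coming back at target 19: the silyl ether is removed first, while C3 is not yet acidic (TBAF, THF, 0 °C), to give (3R,4S)-3-(2,2-dimethylchroman-6-yl)-8-(3-methylbut-2-en-1-yl)chroman-4,7-diol F4. The para-hydroxybenzylic alcohol is then oxidised selectively with activated MnO2 (CH2Cl2, rt) under neutral heterogeneous conditions, so the ketone is formed last and meets neither fluoride nor base.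

**Further compounds**

F1 | step 8 | rac-3-(2,2-dimethylchroman-6-yl)-8-(3-methylbut-2-en-1-yl)-7-[(triisopropylsilyl)oxy]chroman-4-one | CC(C)=CCc1c(O[Si](C(C)C)(C(C)C)C(C)C)ccc2c1OCC(c1ccc3OC(C)(C)CCc3c1)C2=O
F2 | step 8 | (3R,4R)-3-(2,2-dimethylchroman-6-yl)-8-(3-methylbut-2-en-1-yl)-7-[(triisopropylsilyl)oxy]chroman-4-ol | CC(C)=CCc1c(O[Si](C(C)C)(C(C)C)C(C)C)ccc2c1OC[C@@H](c1ccc3OC(C)(C)CCc3c1)[C@H]2O
F3 | step 3 | 7-hydroxy-8-iodochroman-4-one | O=C1CCOc2c(I)c(O)ccc12
F4 | step 11 | (3R,4S)-3-(2,2-dimethylchroman-6-yl)-8-(3-methylbut-2-en-1-yl)chroman-4,7-diol | CC(C)=CCc1c(O)ccc2c1OC[C@@H](c1ccc3OC(C)(C)CCc3c1)[C@@H]2O
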